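**Retrosynthetic overview**
1. Pakyonol ⇒ open-chain bromo-styrene 15. The 20-membered ring is closed last, at the ring-B aryl–CH2 bond, by addition of a ring-B aryl radical to the ring-C vinyl group.
2. 15 ⇒ iodophenol 14 (iodide-selective vinylation) ⇒ bibenzyl phenol 8 + 2-fluoro-5-iodobenzaldehyde 11 (SNAr, then Dakin to unmask the ring-C OH).
3. 8 ⇒ aryl iodide 5 + 3-vinylphenol 7 by an intermolecular, iodide-selective radical hydroarylation (ring-A aryl–CH2 bond).
4. 5 ⇒ guaiacol + 1-bromo-4-iodobenzene (Ullmann ether, then iodination para to OMe). Halogen hierarchy: ring-A I (first radical step) > ring-C I (Suzuki) > ring-B Br (macrocyclisation).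
5. All four benzene rings are bought (catechol, 1-bromo-4-iodobenzene, 3-bromophenol, 1-fluoro-4-iodobenzene); the macrocycle is the only ring formed.

Assumption: pakyonol has no stereocentre and its 20-membered ring is taken as conformationally mobile, so the "single enantiomer" is the one achiral compound and no step needs stereocontrol.

**Route**

Step 1
Reactants: 1 catechol
Product: 2 guaiacol (2-methoxyphenol)
Conditions: MeI (1.0 equiv), K2CO3 (1.0 equiv), acetone, reflux; base extraction to remove veratrole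
Reagents that add atoms: iodomethane, CI
Why: Williamson mono-O-methylation with limiting MeI; the phenolic product is separated from neutral veratrole and water-soluble catechol by extraction.

Step 2
Reactants: 2 guaiacol; 3 1-bromo-4-iodobenzene (1.3 equiv)
Product: 4 1-(4-bromophenoxy)-2-methoxybenzene
Conditions: CuI (10 mol %), picolinic acid (20 mol %), K3PO4 (2 equiv), DMSO, 80 °C
Reagents that add atoms: none
Why: Ullmann diaryl ether coupling; the C–I bond reacts much faster than C–Br at 80 °C, so the bromide is kept for the final step.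

Step 3
Reactants: 4 1-(4-bromophenoxy)-2-methoxybenzene
Product: 5 2-(4-bromophenoxy)-4-iodo-1-methoxybenzene
Conditions: NIS (1.05 equiv), TFA (0.3 equiv), MeCN, rt
Reagents that add atoms: N-iodosuccinimide, O=C1CCC(=O)N1I
Why: Electrophilic aromatic iodination goes para to OMe, the strongest donor; ring B is deactivated by Br and blocked at its para position.

Step 4
Reactants: 6 3-bromophenol
Product: 7 3-ethenylphenol (3-vinylphenol)
Conditions: vinylBpin (1.2 equiv), Pd(dppf)Cl2 (3 mol %), K2CO3 (3 equiv), dioxane/H2O 4:1, 80 °C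
Reagents that add atoms: vinylboronic acid pinacol ester, C=CB1OC(C)(C)C(C)(C)O1
Why: Suzuki–Miyaura vinylation of an aryl bromide; the free phenol is tolerated as its phenoxide.

Step 5
Reactants: 5 2-(4-bromophenoxy)-4-iodo-1-methoxybenzene; 7 3-ethenylphenol (4 equiv)
Product: 8 3-{2-[3-(4-bromophenoxy)-4-methoxyphenyl]ethyl}phenol
Conditions: fac-Ir(ppy)3 (2 mol %), Hantzsch ester (1.5 equiv, in portions), CySH (10 mol %), NaHCO3 (2 equiv), DMSO/H2O 5:1, 450 nm LEDs, rt
Reagents that add atoms: none
Why: Photoredox radical hydroarylation: excited Ir(ppy)3 reduces only the C–I bond, the aryl radical adds to the terminal carbon of the styrene (anti-Markovnikov, Giese-type), and the benzylic radical takes H from thiol/Hantzsch ester; the C–Br bond is untouched.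

Step 6
Reactants: 9 1-fluoro-4-iodobenzene
Product: 11 2-fluoro-5-iodobenzaldehyde, via (2-fluoro-5-iodophenyl)lithium 10 (not isolated)
Conditions: LDA (1.05 equiv), THF, −78 °C; DMF (1.5 equiv), −78 → 0 °C; H2O
Reagents that add atoms: N,N-dimethylformamide, CN(C)C=O
Why: Fluorine-directed ortho-lithiation with the non-nucleophilic base LDA (no I/Li exchange at −78 °C), then formylation with DMF.

Step 7
Reactants: 8 3-{2-[3-(4-bromophenoxy)-4-methoxyphenyl]ethyl}phenol; 11 2-fluoro-5-iodobenzaldehyde
Product: 12 2-(3-{2-[3-(4-bromophenoxy)-4-methoxyphenyl]ethyl}phenoxy)-5-iodobenzaldehyde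
Conditions: K2CO3 (2 equiv), DMF, 110 °C
Reagents that add atoms: none
Why: SNAr of the phenoxide on the fluoride activated by the ortho-formyl group; aryl I and Br are inert without a metal catalyst.

Step 8
Reactants: 12 2-(3-{2-[3-(4-bromophenoxy)-4-methoxyphenyl]ethyl}phenoxy)-5-iodobenzaldehyde
Product: 14 2-(3-{2-[3-(4-bromophenoxy)-4-methoxyphenyl]ethyl}phenoxy)-5-iodophenol, via aryl formate 13 (not isolated)
Conditions: mCPBA (1.3 equiv), NaHCO3, CH2Cl2, 0 °C → rt; Na2S2O3 wash; then K2CO3 (cat.), MeOH, rt
Reagents that add atoms: meta-chloroperoxybenzoic acid, OOC(=O)c1cccc(Cl)c1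
Why: Baeyer–Villiger (Dakin-type) oxidation; the electron-rich ortho-aryloxy aryl group migrates to give the formate, which is methanolysed to the phenol; no alkene is present yet.

Step 9
Reactants: 14 2-(3-{2-[3-(4-bromophenoxy)-4-methoxyphenyl]ethyl}phenoxy)-5-iodophenol
Product: 15 2-(3-{2-[3-(4-bromophenoxy)-4-methoxyphenyl]ethyl}phenoxy)-5-ethenylphenol
Conditions: vinylBpin (1.1 equiv), Pd(PPh3)4 (3 mol %), K2CO3 (3 equiv), dioxane/H2O 4:1, 60 °C
Reagents that add atoms: vinylboronic acid pinacol ester, C=CB1OC(C)(C)C(C)(C)O1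
Why: Chemoselective Suzuki–Miyaura vinylation; oxidative addition to C–I is far faster than to C–Br with a PPh3 catalyst at 60 °C, so the ring-B bromide survives.

Step 10
Reactants: 15 2-(3-{2-[3-(4-bromophenoxy)-4-methoxyphenyl]ethyl}phenoxy)-5-ethenylphenol
Product: 16 pakyonol
Conditions: 10-phenylphenothiazine (20 mol %), Hantzsch ester (1.5 equiv), CySH (10 mol %), NaHCO3 (2 equiv), degassed MeCN/H2O 9:1, 390 nm LEDs, 25 °C; 15 and Hantzsch ester added by syringe pump over 12 h, final 1 mM
Reagents that add atoms: none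
Why: Proposed new method: excited phenothiazine (about −2.1 V) cleaves the ring-B C–Br bond to an aryl radical, which adds to the terminal carbon of the ring-C styrene (intermolecular k about 10^8 M^-1 s^-1, so an estimated 10^6–10^7 s^-1 for this pre-bent bis(diaryl ether), faster than H-abstraction from MeCN or from the sub-millimolar H-donors), and the benzylic radical is then quenched by thiol/Hantzsch ester to give the saturated bridge and the 20-membered ring directly; the closest known reaction types are the intermolecular photoredox anti-Markovnikov hydroarylation of alkenes with aryl halides (as in step 5) and tin-hydride radical macrocyclisations; no stereocentre is formed.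

**Compound list**
1 | catechol (benzene-1,2-diol) | Oc1ccccc1O | starting material
2 | guaiacol (2-methoxyphenol) | COc1ccccc1O | intermediate
3 | 1-bromo-4-iodobenzene | Brc1ccc(I)cc1 | starting material
4 | 1-(4-bromophenoxy)-2-methoxybenzene | COc1ccccc1Oc1ccc(Br)cc1 | intermediate
5 | 2-(4-bromophenoxy)-4-iodo-1-methoxybenzene | COc1ccc(I)cc1Oc1ccc(Br)cc1 | intermediate
6 | 3-bromophenol | Oc1cccc(Br)c1 | starting material
7 | 3-ethenylphenol | C=Cc1cccc(O)c1 | intermediate
8 | 3-{2-[3-(4-bromophenoxy)-4-methoxyphenyl]ethyl}phenol | COc1ccc(CCc2cccc(O)c2)cc1Oc1ccc(Br)cc1 | intermediate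
9 | 1-fluoro-4-iodobenzene | Fc1ccc(I)cc1 | starting material
10 | (2-fluoro-5-iodophenyl)lithium | [Li]c1cc(I)ccc1F | intermediate
11 | 2-fluoro-5-iodobenzaldehyde | O=Cc1cc(I)ccc1F | intermediate
12 | 2-(3-{2-[3-(4-bromophenoxy)-4-methoxyphenyl]ethyl}phenoxy)-5-iodobenzaldehyde | COc1ccc(CCc2cccc(Oc3ccc(I)cc3C=O)c2)cc1Oc1ccc(Br)cc1 | intermediate
13 | 2-(3-{2-[3-(4-bromophenoxy)-4-methoxyphenyl]ethyl}phenoxy)-5-iodophenyl formate | COc1ccc(CCc2cccc(Oc3ccc(I)cc3OC=O)c2)cc1Oc1ccc(Br)cc1 | intermediate
14 | 2-(3-{2-[3-(4-bromophenoxy)-4-methoxyphenyl]ethyl}phenoxy)-5-iodophenol | COc1ccc(CCc2cccc(Oc3ccc(I)cc3O)c2)cc1Oc1ccc(Br)cc1 | intermediate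
15 | 2-(3-{2-[3-(4-bromophenoxy)-4-methoxyphenyl]ethyl}phenoxy)-5-ethenylphenol | COc1ccc(CCc2cccc(Oc3ccc(C=C)cc3O)c2)cc1Oc1ccc(Br)cc1 | intermediate
16 | pakyonol | COc1ccc2cc1Oc1ccc(cc1)CCc1ccc(c(O)c1)Oc1cccc(c1)CC2 | target

**Step count**
Total steps: 10. Longest linear sequence: 8 (steps 1, 2, 3, 5, 7, 8, 9, 10, from catechol); steps 4 and 6 are one-step side branches.

**Steps most likely to fail, with fallbacks**

Step 10 (aryl-radical macrocyclisation). The aryl radical may be reduced by solvent or H-donor before it reaches the alkene, giving the debrominated open chain, or it may abstract the phenolic H. The fallback sets out from 15 and comes back at 16, and swaps the short-lived aryl radical for a long-lived primary alkyl radical. Hydroboration of 15 with 9-BBN (2.2 equiv) and NaOH/H2O2 gives the primary alcohol 2-(3-{2-[3-(4-bromophenoxy)-4-methoxyphenyl]ethyl}phenoxy)-5-(2-hydroxyethyl)phenol F1. Appel bromination (CBr4, PPh3, CH2Cl2, 0 °C) gives 5-(2-bromoethyl)-2-(3-{2-[3-(4-bromophenoxy)-4-methoxyphenyl]ethyl}phenoxy)phenol F2. Nickel-catalysed intramolecular reductive cross-electrophile coupling (NiBr2·glyme, dtbbpy, Mn, NaI, DMA, 60 °C, slow addition) then closes the same aryl–CH2 bond by capture of the alkyl radical at the aryl-nickel centre, giving 16.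

Step 5 (intermolecular hydroarylation). Hydrodeiodination of 5, partial loss of the bromide, or interference by the free phenols could lower the yield. The fallback sets out from 5 and 7 and comes back at 8. An iodide-selective Heck coupling (Pd(OAc)2, Bu4NBr, K2CO3, DMF, 80 °C) gives the stilbene 3-{(E)-2-[3-(4-bromophenoxy)-4-methoxyphenyl]ethenyl}phenol F3. Diimide reduction (TsNHNH2, NaOAc, THF/H2O, reflux) saturates the alkene without touching C–Br and gives 8.

Step 9 (iodide-selective vinylation). Any coupling at the ring-B bromide destroys the radical precursor and gives a divinyl by-product that is hard to separate. The fallback sets out from 14 and comes back at 15 and avoids palladium. Iodine–magnesium exchange (i-PrMgCl·LiCl, 3 equiv, THF, 25 °C; the first equivalent deprotonates the phenol, the bromide is not exchanged) followed by DMF gives 4-(3-{2-[3-(4-bromophenoxy)-4-methoxyphenyl]ethyl}phenoxy)-3-hydroxybenzaldehyde F4. Wittig methylenation (Ph3PCH3Br, KOtBu, 2.5 equiv, THF, 0 °C) gives 15.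

**Further compounds**
F1 | step 10 | 2-(3-{2-[3-(4-bromophenoxy)-4-methoxyphenyl]ethyl}phenoxy)-5-(2-hydroxyethyl)phenol | COc1ccc(CCc2cccc(Oc3ccc(CCO)cc3O)c2)cc1Oc1ccc(Br)cc1
F2 | step 10 | 5-(2-bromoethyl)-2-(3-{2-[3-(4-bromophenoxy)-4-methoxyphenyl]ethyl}phenoxy)phenol | COc1ccc(CCc2cccc(Oc3ccc(CCBr)cc3O)c2)cc1Oc1ccc(Br)cc1
F3 | step 5 | 3-{(E)-2-[3-(4-bromophenoxy)-4-methoxyphenyl]ethenyl}phenol | COc1ccc(/C=C/c2cccc(O)c2)cc1Oc1ccc(Br)cc1
F4 | step 9 | 4-(3-{2-[3-(4-bromophenoxy)-4-methoxyphenyl]ethyl}phenoxy)-3-hydroxybenzaldehyde | COc1ccc(CCc2cccc(Oc3ccc(C=O)cc3O)c2)cc1Oc1ccc(Br)cc1
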